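**Plan**
- Retrosynthesis: the acid, phenol and carbinol are unmasked last (from methyl ester, aryl TBS ether and ketone). The 14-membered ring is cut at the single bond between the ring CH2 and the methyl-bearing alkene carbon, the enoate C=C by a Wittig disconnection, and the aryl fragment back through the cyclopropane, the O–CMe2 ether bond and the aryl–CH2 bond (Claisen).
- Enabling feature: the CH(OH)–CH2–CH2 segment between the gem-dimethyl ether carbon and the methyl-bearing alkene carbon of the 14-membered ring is a latent ketone homoenolate. It is stored as a 1-substituted cyclopropanol made from the aryloxyisobutyrate ester.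
- Forward: the aryl fragment (steps 1–5) and the iodoalkenyl ylide (steps 6–9) are joined by a Wittig reaction (step 10). The only ring formed in the route, the macrocycle, is closed in step 11 by palladium-catalysed cyclopropanol ring opening and cross-coupling onto the (Z)-alkenyl iodide. Reduction and deprotection follow (steps 12–13).
- Stereochemistry: the E-enoate comes from the stabilised-ylide Wittig reaction. The Z methyl alkene comes from the Stork–Zhao iodoalkene and is carried through the coupling with retention. The single stereocentre (R carbinol) comes from CBS reduction of the macrocyclic ketone with the (S)-oxazaborolidine.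

Key step: step 11

Assumption: the target SMILES is read as (E)-enoate, (Z)-methyl alkene and (R)-carbinol, and 3-(tert-butyldimethylsilyloxy)propanal is taken as a catalogue aldehyde (otherwise one oxidation of the commercial alcohol would be added).

**Route**

Step 1
Reactants: 1 4-(tert-butyldimethylsilyloxy)phenol; 2 allyl bromide
Product: 3 1-(allyloxy)-4-(tert-butyldimethylsilyloxy)benzene
Conditions: K2CO3, acetone, reflux
Reagents that add atoms: allyl bromide (2), C=CCBr
Why: Williamson O-allylation of the phenoxide with a reactive allylic bromide should be clean, and the aryl silyl ether is expected to survive anhydrous K2CO3 in acetone.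

Step 2
Reactants: 3 1-(allyloxy)-4-(tert-butyldimethylsilyloxy)benzene
Product: 4 2-allyl-4-(tert-butyldimethylsilyloxy)phenol
Conditions: PhNEt2, 190 °C (sealed tube)
Reagents that add atoms: none
Why: Aromatic Claisen rearrangement ([3,3]-sigmatropic shift, then tautomerisation) should deliver the allyl group to one of the two equivalent ortho positions, the para position being blocked by the silyloxy group.

Step 3
Reactants: 4 2-allyl-4-(tert-butyldimethylsilyloxy)phenol; 5 ethyl 2-bromo-2-methylpropanoate
Product: 6 ethyl 2-[2-allyl-4-(tert-butyldimethylsilyloxy)phenoxy]-2-methylpropanoate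
Conditions: K2CO3, MeCN, reflux (excess 5)
Reagents that add atoms: ethyl 2-bromo-2-methylpropanoate (5), CCOC(=O)C(C)(C)Br
Why: Williamson-type O-alkylation of a phenoxide with the tertiary α-bromo ester is the standard entry to aryloxyisobutyrates, the excess of 5 making up for its loss to methacrylate by elimination.

Step 4
Reactants: 6 ethyl 2-[2-allyl-4-(tert-butyldimethylsilyloxy)phenoxy]-2-methylpropanoate
Product: 7 1-{2-[2-allyl-4-(tert-butyldimethylsilyloxy)phenoxy]propan-2-yl}cyclopropan-1-ol
Conditions: EtMgBr (3 equiv, slow addition), Ti(OiPr)4 (0.3 equiv), THF, 0 °C → rt; aq. NH4Cl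
Reagents that add atoms: ethylmagnesium bromide, CC[Mg]Br
Why: Kulinkovich cyclopropanation, in which the titanacyclopropane generated from EtMgBr and Ti(OiPr)4 adds twice to the ester carbonyl, should give the 1-substituted cyclopropanol, since with the ethyl Grignard reagent exchange of titanium-bound ethylene for the unactivated allyl alkene is slow and the aryl silyl ether is a spectator.

Step 5
Reactants: 7 1-{2-[2-allyl-4-(tert-butyldimethylsilyloxy)phenoxy]propan-2-yl}cyclopropan-1-ol
Product: 9 2-[5-(tert-butyldimethylsilyloxy)-2-{[2-(1-hydroxycyclopropyl)propan-2-yl]oxy}phenyl]acetaldehyde, via secondary ozonide 8 (not isolated)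
Conditions: O3, CH2Cl2, −78 °C (Sudan Red 7B as end-point indicator); PPh3, −78 °C → rt; crude aldehyde used at once
Reagents that add atoms: ozone, [O-][O+]=O
Why: Ozonolysis with reductive work-up cleaves the monosubstituted alkene, by far the most ozone-reactive site, the indicator dye stopping the gas flow before the electron-rich arene or the tertiary cyclopropanol is attacked.

Step 6
Reactants: 10 3-(tert-butyldimethylsilyloxy)propanal; 11 ethyltriphenylphosphonium iodide
Product: 12 (Z)-tert-butyl[(4-iodopent-3-en-1-yl)oxy]dimethylsilane
Conditions: 11, n-BuLi, THF, rt; I2, −78 °C; NaHMDS, −20 °C; then 10, −78 °C → rt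
Reagents that add atoms: ethyltriphenylphosphonium iodide (11), CC[P+](c1ccccc1)(c1ccccc1)c1ccccc1.[I-]; iodine, II
Why: Stork–Zhao olefination, in which the non-stabilised α-iodo ylide Ph3P=C(I)CH3 adds to the aldehyde under kinetic control at low temperature, should give the 2-iodo-2-alkene with iodine cis to the chain (Z).

Step 7
Reactants: 12 (Z)-tert-butyl[(4-iodopent-3-en-1-yl)oxy]dimethylsilane
Product: 13 (Z)-4-iodopent-3-en-1-ol
Conditions: CSA (10 mol%), MeOH, 0 °C → rt
Reagents that add atoms: none
Why: Acid-catalysed methanolysis removes a primary alkyl TBS ether under conditions that leave the alkenyl iodide untouched.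

Step 8
Reactants: 13 (Z)-4-iodopent-3-en-1-ol
Product: 14 (Z)-2,5-diiodopent-2-ene
Conditions: PPh3, I2, imidazole, CH2Cl2, 0 °C → rt, dark
Reagents that add atoms: iodine, II
Why: Appel-type iodination converts the primary alcohol into the iodide by SN2 displacement of the alkoxyphosphonium ion without touching the alkene geometry.

Step 9
Reactants: 14 (Z)-2,5-diiodopent-2-ene; 15 methyl (triphenylphosphoranylidene)acetate
Product: 17 methyl (Z)-6-iodo-2-(triphenylphosphoranylidene)hept-5-enoate, via phosphonium iodide 16 (not isolated)
Conditions: MeCN, reflux; then 1 M NaOH, CH2Cl2, 0 °C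
Reagents that add atoms: methyl (triphenylphosphoranylidene)acetate (15), COC(=O)C=P(c1ccccc1)(c1ccccc1)c1ccccc1
Why: C-Alkylation of the ester-stabilised ylide by the primary alkyl iodide (the sp2 C–I bond cannot react by SN2 and the weakly basic ylide disfavours E2) gives the phosphonium salt, which aqueous NaOH deprotonates to the α-substituted stabilised ylide.

Step 10
Reactants: 9 2-[5-(tert-butyldimethylsilyloxy)-2-{[2-(1-hydroxycyclopropyl)propan-2-yl]oxy}phenyl]acetaldehyde; 17 methyl (Z)-6-iodo-2-(triphenylphosphoranylidene)hept-5-enoate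
Product: 18 methyl (2E,5Z)-2-{2-[5-(tert-butyldimethylsilyloxy)-2-{[2-(1-hydroxycyclopropyl)propan-2-yl]oxy}phenyl]ethylidene}-6-iodohept-5-enoate
Conditions: toluene, rt → 60 °C
Reagents that add atoms: none
Why: Wittig olefination with an α-alkyl, ester-stabilised ylide is reliably E-selective (ester trans to the CH2Ar group), and its neutral conditions spare the enolisable arylacetaldehyde, the free cyclopropanol and the alkenyl iodide.

Step 11
Reactants: 18 methyl (2E,5Z)-2-{2-[5-(tert-butyldimethylsilyloxy)-2-{[2-(1-hydroxycyclopropyl)propan-2-yl]oxy}phenyl]ethylidene}-6-iodohept-5-enoate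
Product: 19 14-membered macrocyclic α-aryloxy ketone (methyl ester; aryl TBS ether; E-enoate; Z methyl alkene)
Conditions: Pd2(dba)3 (5 mol%), XPhos (12 mol%), Cs2CO3 (2 equiv), degassed toluene, 80 °C, syringe-pump addition of 18 (final 2 mM)
Reagents that add atoms: none
Why: Proposed new method: Pd(0) should add oxidatively to the alkenyl C–I bond, the tethered cyclopropanol should displace iodide from palladium with the help of carbonate, and strain-driven β-carbon elimination of the palladium cyclopropanolate should give a β-keto alkylpalladium (homoenolate) whose C(sp3)–C(sp2) reductive elimination forms the CH2–C(CH3)= bond; the closest known reaction type is the intermolecular palladium-catalysed ring-opening cross-coupling of cyclopropanols with aryl and alkenyl halides, which is run here as a macrocyclisation. The 14-membered ring closes end to end by reductive elimination from a 15-membered palladacycle, under slow addition at high dilution, with the ortho-disubstituted arene, the gem-dimethyl group and the two fixed alkene geometries turning the chain ends toward each other. No stereocentre is formed; oxidative addition and reductive elimination at the sp2 carbon proceed with retention, so the Z iodoalkene becomes the Z methyl alkene of the ring, and the two cyclopropane C–C bonds are equivalent, so ring opening has no regiochemical choice. The step needs reductive elimination to outrun β-hydride elimination of the homoenolate (to the vinyl ketone) and Heck-type insertion of the alkenylpalladium into the enoate: the bulky, electron-rich biaryl phosphine speeds reductive elimination, and the trisubstituted, ester-bearing alkene is a poor insertion partner. Methyl ester, aryl silyl ether and enoate should be inert to Cs2CO3 in dry toluene.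

Step 12
Reactants: 19 14-membered macrocyclic α-aryloxy ketone
Product: 20 (R)-configured macrocyclic carbinol (methyl ester; aryl TBS ether)
Conditions: (S)-Me-CBS (0.3 equiv), catecholborane (2 equiv), toluene, −78 → −40 °C; MeOH, aq. NaHCO3
Reagents that add atoms: none
Why: Corey–Bakshi–Shibata reduction, in which the ketone binds the boron of the (S)-oxazaborolidine with its larger substituent (the quaternary aryloxy-bearing carbon) turned away and hydride is delivered from the nitrogen-bound borane to one face, should set the new stereocentre R by catalyst control (the sense known for tert-alkyl ketones), while catecholborane at low temperature neither hydroborates the trisubstituted alkenes nor reduces the ester.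

Step 13
Reactants: 20 (R)-configured macrocyclic carbinol (methyl ester; aryl TBS ether)
Product: 22 target, via phenol methyl ester 21 (not isolated)
Conditions: LiOH·H2O (10 equiv), degassed THF/MeOH/H2O, rt → 45 °C; then 1 M HCl to pH 3, 0 °C
Reagents that add atoms: lithium hydroxide, [Li+].[OH-]
Why: Hydroxide first cleaves the phenolic silyl ether (phenoxide is a good leaving group from silicon) and then saponifies the methyl enoate, and neither the carbinol stereocentre nor the thermodynamically preferred E-enoate should be affected before mild acidification liberates the acid and the phenol.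

**Compound list**

1 | 4-(tert-butyldimethylsilyloxy)phenol | CC(C)(C)[Si](C)(C)Oc1ccc(O)cc1 | starting material
2 | allyl bromide | C=CCBr | starting material
3 | 1-(allyloxy)-4-(tert-butyldimethylsilyloxy)benzene | C=CCOc1ccc(O[Si](C)(C)C(C)(C)C)cc1 | intermediate
4 | 2-allyl-4-(tert-butyldimethylsilyloxy)phenol | C=CCc1cc(O[Si](C)(C)C(C)(C)C)ccc1O | intermediate
5 | ethyl 2-bromo-2-methylpropanoate | CCOC(=O)C(C)(C)Br | starting material
6 | ethyl 2-[2-allyl-4-(tert-butyldimethylsilyloxy)phenoxy]-2-methylpropanoate | CCOC(=O)C(C)(C)Oc1ccc(O[Si](C)(C)C(C)(C)C)cc1CC=C | intermediate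
7 | 1-{2-[2-allyl-4-(tert-butyldimethylsilyloxy)phenoxy]propan-2-yl}cyclopropan-1-ol | OC1(CC1)C(C)(C)Oc1ccc(O[Si](C)(C)C(C)(C)C)cc1CC=C | intermediate
8 | secondary ozonide of 7 (1,2,4-trioxolan-3-ylmethyl group in place of allyl; not isolated) | OC1(CC1)C(C)(C)Oc1ccc(O[Si](C)(C)C(C)(C)C)cc1CC1OCOO1 | intermediate
9 | 2-[5-(tert-butyldimethylsilyloxy)-2-{[2-(1-hydroxycyclopropyl)propan-2-yl]oxy}phenyl]acetaldehyde | OC1(CC1)C(C)(C)Oc1ccc(O[Si](C)(C)C(C)(C)C)cc1CC=O | intermediate
10 | 3-(tert-butyldimethylsilyloxy)propanal | CC(C)(C)[Si](C)(C)OCCC=O | starting material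
11 | ethyltriphenylphosphonium iodide | CC[P+](c1ccccc1)(c1ccccc1)c1ccccc1.[I-] | starting material
12 | (Z)-tert-butyl[(4-iodopent-3-en-1-yl)oxy]dimethylsilane | CC(C)(C)[Si](C)(C)OCC/C=C(C)\I | intermediate
13 | (Z)-4-iodopent-3-en-1-ol | OCC/C=C(C)\I | intermediate
14 | (Z)-2,5-diiodopent-2-ene | ICC/C=C(C)\I | intermediate
15 | methyl (triphenylphosphoranylidene)acetate | COC(=O)C=P(c1ccccc1)(c1ccccc1)c1ccccc1 | starting material
16 | [(Z)-6-iodo-1-methoxy-1-oxohept-5-en-2-yl]triphenylphosphonium iodide (not isolated) | COC(=O)C(CC/C=C(C)\I)[P+](c1ccccc1)(c1ccccc1)c1ccccc1.[I-] | intermediate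
17 | methyl (Z)-6-iodo-2-(triphenylphosphoranylidene)hept-5-enoate | COC(=O)C(CC/C=C(C)\I)=P(c1ccccc1)(c1ccccc1)c1ccccc1 | intermediate
18 | methyl (2E,5Z)-2-{2-[5-(tert-butyldimethylsilyloxy)-2-{[2-(1-hydroxycyclopropyl)propan-2-yl]oxy}phenyl]ethylidene}-6-iodohept-5-enoate | OC1(CC1)C(C)(C)Oc1ccc(O[Si](C)(C)C(C)(C)C)cc1C/C=C(C(=O)OC)\CC/C=C(C)\I | intermediate
19 | macrocyclic ketone: benzo-fused 14-membered ring in which the chain ArO–C(CH3)2–C(=O)–CH2–CH2–C(CH3)=CH–CH2–CH2–C(CO2CH3)=CH–CH2 returns to the ortho carbon of the arene; Z methyl alkene, E enoate, OTBS para to the ring oxygen | C/C1=C/CC/C(C(=O)OC)=C\Cc2cc(O[Si](C)(C)C(C)(C)C)ccc2OC(C)(C)C(=O)CC1 | intermediate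
20 | (R)-carbinol of 19 (C=O replaced by (R)-CH(OH); methyl ester; aryl TBS ether) | C/C1=C/CC/C(C(=O)OC)=C\Cc2cc(O[Si](C)(C)C(C)(C)C)ccc2OC(C)(C)[C@H](O)CC1 | intermediate
21 | methyl ester of the target (free phenol, (R)-carbinol; not isolated) | C/C1=C/CC/C(C(=O)OC)=C\Cc2cc(O)ccc2OC(C)(C)[C@H](O)CC1 | intermediate
22 | target | C/C1=C/CC/C(C(=O)O)=C\Cc2cc(O)ccc2OC(C)(C)[C@H](O)CC1 | target

**Totals**

Total step count: 13.
Longest linear sequence: 9 steps (steps 1–5 and 10–13); the side chain (steps 6–9) is a four-step branch.

**Steps most likely to fail, with fallbacks**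

1. Step 11. β-Hydride elimination of the β-keto alkylpalladium, Heck-type insertion into the enoate, or intermolecular coupling may outrun the ring-closing reductive elimination. The fallback uses known chemistry only: it makes the CH2–C(CH3)= bond intermolecularly and closes the ring at the enoate alkene instead. It sets out from diiodide 14 and cyclopropanol 7 and returns at ketone 19.
 - Diiodide 14 should alkylate the sodium salt of trimethyl phosphonoacetate (NaH, THF/DMSO) at its sp3 carbon to give methyl (Z)-2-(dimethoxyphosphoryl)-6-iodohept-5-enoate F1.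
 - Bimolecular palladium-catalysed ring-opening coupling of cyclopropanol 7 with F1 (same catalyst and base as in step 11, normal concentration) should give the open-chain ketone methyl (Z)-10-[2-allyl-4-(tert-butyldimethylsilyloxy)phenoxy]-2-(dimethoxyphosphoryl)-6,10-dimethyl-9-oxoundec-5-enoate F2.
 - Horner–Wadsworth–Emmons methylenation with paraformaldehyde and K2CO3 in THF should convert it into methyl (Z)-10-[2-allyl-4-(tert-butyldimethylsilyloxy)phenoxy]-6,10-dimethyl-2-methylidene-9-oxoundec-5-enoate F3.
 - Ring-closing metathesis between the 2-methylidene group and the aryl allyl group (Hoveyda–Grubbs II, toluene, 80 °C, high dilution) should close the 14-membered ring as the thermodynamically preferred E-enoate, that is ketone 19.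

2. Step 5. Over-oxidation (oxidative opening of the free cyclopropanol or attack on the electron-rich arene) and self-condensation of the arylacetaldehyde during isolation may erode the material. The fallback carries out the alkene cleavage before the cyclopropanol exists and keeps the aldehyde masked through the Kulinkovich step. It sets out from ester 6 and returns at aldehyde 9.
 - Ozonolysis of 6 (O3, CH2Cl2, −78 °C; PPh3) should pass through the ozonide ethyl 2-[4-(tert-butyldimethylsilyloxy)-2-(1,2,4-trioxolan-3-ylmethyl)phenoxy]-2-methylpropanoate F4 to ethyl 2-[4-(tert-butyldimethylsilyloxy)-2-(2-oxoethyl)phenoxy]-2-methylpropanoate F5.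
 - Acetalisation (HC(OMe)3, PPTS, MeOH) should give ethyl 2-[4-(tert-butyldimethylsilyloxy)-2-(2,2-dimethoxyethyl)phenoxy]-2-methylpropanoate F6.
 - Kulinkovich cyclopropanation as in step 4 should give 1-{2-[4-(tert-butyldimethylsilyloxy)-2-(2,2-dimethoxyethyl)phenoxy]propan-2-yl}cyclopropan-1-ol F7.
 - Mild hydrolysis of the dimethyl acetal (PPTS, acetone/H2O, rt) should release aldehyde 9 immediately before the Wittig step.

3. Step 12. Facial selectivity may be poor, or the reduction sluggish, because the ketone is hindered and sits in a macrocycle whose conformation could override the catalyst. The fallback gives up reagent control in favour of resolution with recycling. It sets out from ketone 19 and returns at carbinol 20.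
 - NaBH4 in MeOH at 0 °C should give the racemic carbinol (methyl ester, aryl TBS ether) F8.
 - Preparative chromatography on a chiral stationary phase separates 20 from its enantiomer, the (S)-carbinol F9.
 - F9 is returned to ketone 19 by Dess–Martin oxidation and reduced again.

**Further compounds**

F1 | step 11 | methyl (Z)-2-(dimethoxyphosphoryl)-6-iodohept-5-enoate | COC(=O)C(CC/C=C(C)\I)P(=O)(OC)OC
F2 | step 11 | methyl (Z)-10-[2-allyl-4-(tert-butyldimethylsilyloxy)phenoxy]-2-(dimethoxyphosphoryl)-6,10-dimethyl-9-oxoundec-5-enoate | COC(=O)C(CC/C=C(C)\CCC(=O)C(C)(C)Oc1ccc(O[Si](C)(C)C(C)(C)C)cc1CC=C)P(=O)(OC)OC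
F3 | step 11 | methyl (Z)-10-[2-allyl-4-(tert-butyldimethylsilyloxy)phenoxy]-6,10-dimethyl-2-methylidene-9-oxoundec-5-enoate | COC(=O)C(=C)CC/C=C(C)\CCC(=O)C(C)(C)Oc1ccc(O[Si](C)(C)C(C)(C)C)cc1CC=C
F4 | step 5 | ethyl 2-[4-(tert-butyldimethylsilyloxy)-2-(1,2,4-trioxolan-3-ylmethyl)phenoxy]-2-methylpropanoate | CCOC(=O)C(C)(C)Oc1ccc(O[Si](C)(C)C(C)(C)C)cc1CC1OCOO1
F5 | step 5 | ethyl 2-[4-(tert-butyldimethylsilyloxy)-2-(2-oxoethyl)phenoxy]-2-methylpropanoate | CCOC(=O)C(C)(C)Oc1ccc(O[Si](C)(C)C(C)(C)C)cc1CC=O
F6 | step 5 | ethyl 2-[4-(tert-butyldimethylsilyloxy)-2-(2,2-dimethoxyethyl)phenoxy]-2-methylpropanoate | CCOC(=O)C(C)(C)Oc1ccc(O[Si](C)(C)C(C)(C)C)cc1CC(OC)OC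
F7 | step 5 | 1-{2-[4-(tert-butyldimethylsilyloxy)-2-(2,2-dimethoxyethyl)phenoxy]propan-2-yl}cyclopropan-1-ol | OC1(CC1)C(C)(C)Oc1ccc(O[Si](C)(C)C(C)(C)C)cc1CC(OC)OC
F8 | step 12 | racemic macrocyclic carbinol (methyl ester, aryl TBS ether) | C/C1=C/CC/C(C(=O)OC)=C\Cc2cc(O[Si](C)(C)C(C)(C)C)ccc2OC(C)(C)C(O)CC1
F9 | step 12 | (S)-macrocyclic carbinol, enantiomer of 20 | C/C1=C/CC/C(C(=O)OC)=C\Cc2cc(O[Si](C)(C)C(C)(C)C)ccc2OC(C)(C)[C@@H](O)CC1
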